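**Retrosynthetic overview**
1. The last bond made is C8–CH2. It joins the (2S)-6-Tri-flavanone, whose C8 is the only free A-ring carbon, to the Di o-quinone methide (o-QM).
2. Ring C is the only ring built; all benzene rings are bought. It is closed after the first benzylation by a chalcone-isomerase-type 6-endo oxa-Michael addition of the 3'-Tri-2',4',6'-trihydroxychalcone. This one step fixes O1–C2, the 6-versus-8 pattern and (2S).
3. The chalcone comes from benzaldehyde and 3-Tri-phloroacetophenone. The latter comes from phloroacetophenone (C3 = C5, so no regiochemical question) and the Tri o-QM.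
4. The Di and Tri o-QM precursors are acetonides. They are made by an iterated anionic o-QM sequence (aryl metal para to O, plus O-Boc-salicylaldehyde, plus hydride), with a para-bromination linking the two cycles.
5. Di = 2-hydroxy-5-(2-hydroxybenzyl)benzyl. Tri = 2-hydroxy-5-[2-hydroxy-5-(2-hydroxybenzyl)benzyl]benzyl.

Assumptions: 6-bromo-2,2-dimethyl-4H-1,3-benzodioxine is bought (bulk β-agonist intermediate; otherwise one step from 5-bromosalicyl alcohol and 2,2-dimethoxypropane); the quinidine-derived thiourea is taken as the pseudo-enantiomer that gives (2S), to be checked by CD, and if the sense is opposite the quinine-derived one is used with nothing else changed.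

**Step 1**
Reactants: 1 salicylaldehyde
Product: 2 tert-butyl 2-formylphenyl carbonate (O-Boc-salicylaldehyde)
Conditions: Boc2O (1.05 equiv), i-Pr2NEt (0.2 equiv), DMAP (2 mol %), THF, 0 °C → rt
Reagents that add atoms: di-tert-butyl dicarbonate, CC(C)(C)OC(=O)OC(=O)OC(C)(C)C
Why: DMAP-catalysed O-acylation of the acidic phenol (carbonate formation) installs the group that later migrates and leaves in the anionic o-QM cascade.

**Step 2**
Reactants: 3 6-bromo-2,2-dimethyl-4H-1,3-benzodioxine; 2 tert-butyl 2-formylphenyl carbonate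
Product: 6 2-[(2,2-dimethyl-4H-1,3-benzodioxin-6-yl)methyl]phenol (Di acetonide), via aryl Grignard reagent 4 (not isolated), via aryl-substituted o-quinone methide 5 (not isolated)
Conditions: 3, Mg, THF, 45 °C; add to 2, THF, −78 °C, 30 min; LiBH4 (1.5 equiv), −78 °C → rt; aq NH4Cl
Reagents that add atoms: none
Why: Grignard 1,2-addition, O→O Boc shift and loss of tert-butyl carbonate (Pettus anionic o-QM generation) give 5, and 1,4-hydride addition rearomatises it, so the aryl–CH2–aryl bond sits exactly para to the masked phenol oxygen and ortho to the new free OH.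

**Step 3**
Reactants: 6 Di acetonide
Product: 7 4-bromo-2-[(2,2-dimethyl-4H-1,3-benzodioxin-6-yl)methyl]phenol
Conditions: NBS (1.0 equiv), MeCN, −10 °C, dark
Reagents that add atoms: N-bromosuccinimide, O=C1CCC(=O)N1Br
Why: Electrophilic aromatic bromination goes to the only free-phenol ring and para to its OH in polar MeCN, because the other ring is merely an alkyl aryl ether with its para position blocked.

**Step 4**
Reactants: 7 bromide; 2 tert-butyl 2-formylphenyl carbonate
Product: 10 2-[(2,2-dimethyl-4H-1,3-benzodioxin-6-yl)methyl]-4-(2-hydroxybenzyl)phenol (Tri acetonide), via dilithio species 8 (not isolated), via quinone methide 9 (not isolated)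
Conditions: t-BuLi (3.1 equiv), THF, −78 °C; 2 (1.0 equiv), −78 °C; MgBr2·OEt2 (2.5 equiv), LiBH4 (2 equiv), −78 → 50 °C; aq NH4Cl
Reagents that add atoms: none
Why: Deprotonation and Br/Li exchange give 8, and the same Pettus addition/Boc-shift/elimination/hydride sequence (elimination triggered by Mg2+) repeats the ortho–para CH2 link; the phenolate-stabilised quinone methide 9 needs warming with borohydride, as in borohydride deoxygenations of hydroxybenzhydrols.

**Step 5**
Reactants: 11 2',4',6'-trihydroxyacetophenone (phloroacetophenone); 10 Tri acetonide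
Product: 13 1-(2,4,6-trihydroxy-3-Tri-phenyl)ethanone, via Tri o-quinone methide 12 (not isolated)
Conditions: 11 (4 equiv), TsOH·H2O (10 mol %), HFIP, 40 °C, slow addition of 10
Reagents that add atoms: none
Why: Acid in ionising HFIP opens the acetonide and acetone leaves, then 12 (or its protonated form) is captured by the much more nucleophilic acylphloroglucinol carbon (biomimetic Friedel–Crafts hydroxybenzylation); C3 and C5 of 11 are equivalent, so only mono versus bis matters, and the excess of 11 settles that.

**Step 6**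
Reactants: 13 3-Tri-phloroacetophenone; 14 benzaldehyde
Product: 15 (E)-1-(2,4,6-trihydroxy-3-Tri-phenyl)-3-phenylprop-2-en-1-one (chalcone)
Conditions: PhCHO (3 equiv), 50 % aq KOH/EtOH, Ar, rt, 48 h; pour into ice-cold 2 M HCl, extract cold, use at once
Reagents that add atoms: none
Why: In this Claisen–Schmidt condensation concentrated alkali holds the 2',6'-dihydroxychalcone open as its polyphenolate, and fast cold acidification delivers the (E)-chalcone before it can cyclise.

**Step 7**
Reactants: 15 chalcone
Product: 16 (2S)-5,7-dihydroxy-2-phenyl-6-Tri-chroman-4-one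
Conditions: 9-amino(9-deoxy)-epi-quinidine 3,5-(CF3)2C6H3-thiourea (10 mol %), toluene/THF 4:1, −20 °C, 72 h; SiO2 (removes 8-isomer); recrystallise to >99 % ee
Reagents that add atoms: none
Why: Proposed new method: this is a chalcone-isomerase-type 6-endo-trig intramolecular oxa-Michael addition in which the thiourea binds the carbonyl/enolate oxygen and the quinuclidine deprotonates the attacking phenol; the 3'-benzyl group buttresses and shields the 2'-OH in its hydrogen bond to C=O, so the unflanked and more acidic 6'-OH attacks and puts Tri at C6 (the same intrinsic bias that makes 3'-prenyl-2',4',6'-trihydroxychalcone close mainly to the 6-prenylflavanone), while the chiral ion pair exposes one face of Cβ and sets (2S) under kinetic control in an aprotic medium where the background cyclisation is slow; the closest known reactions are cinchona-thiourea oxa-Michael cyclisations of activated 2'-hydroxychalcones and cinchona-alkaloid cyclisations of 2',6'-dihydroxychalcones.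

**Step 8**
Reactants: 16 (2S)-6-Tri-flavanone; 6 Di acetonide
Product: 18 sarmentosumin D [(2S)-5,7-dihydroxy-2-phenyl-6-Tri-8-Di-chroman-4-one], via Di o-quinone methide 17 (not isolated)
Conditions: TsOH·H2O (5 mol %), HFIP, 25 °C, 6 (1.2 equiv) by syringe pump over 6 h
Reagents that add atoms: none
Why: In this o-QM Friedel–Crafts hydroxybenzylation, as in step 5, C8 is the only free carbon of the phloroglucinol ring and far more nucleophilic than the para positions of the side-chain phenols, and base-free conditions at 25 °C avoid the retro-oxa-Michael opening that would scramble C2 and the 6/8 pattern.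

**Compound list**
1 | salicylaldehyde | O=Cc1ccccc1O | starting material
2 | tert-butyl 2-formylphenyl carbonate | CC(C)(C)OC(=O)Oc1ccccc1C=O | intermediate
3 | 6-bromo-2,2-dimethyl-4H-1,3-benzodioxine | CC1(C)OCc2cc(Br)ccc2O1 | starting material
4 | (2,2-dimethyl-4H-1,3-benzodioxin-6-yl)magnesium bromide | CC1(C)OCc2cc([Mg]Br)ccc2O1 | intermediate
5 | 6-[(2,2-dimethyl-4H-1,3-benzodioxin-6-yl)methylidene]cyclohexa-2,4-dien-1-one | O=C1C=CC=CC1=Cc1ccc2OC(C)(C)OCc2c1 | intermediate
6 | 2-[(2,2-dimethyl-4H-1,3-benzodioxin-6-yl)methyl]phenol (Di acetonide) | CC1(C)OCc2cc(Cc3ccccc3O)ccc2O1 | intermediate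
7 | 4-bromo-2-[(2,2-dimethyl-4H-1,3-benzodioxin-6-yl)methyl]phenol | CC1(C)OCc2cc(Cc3cc(Br)ccc3O)ccc2O1 | intermediate
8 | lithium 2-[(2,2-dimethyl-4H-1,3-benzodioxin-6-yl)methyl]-4-lithiophenolate | CC1(C)OCc2cc(Cc3cc([Li])ccc3O[Li])ccc2O1 | intermediate
9 | 6-({3-[(2,2-dimethyl-4H-1,3-benzodioxin-6-yl)methyl]-4-hydroxyphenyl}methylidene)cyclohexa-2,4-dien-1-one (present as its phenolate) | O=C1C=CC=CC1=Cc1ccc(O)c(Cc2ccc3OC(C)(C)OCc3c2)c1 | intermediate
10 | 2-[(2,2-dimethyl-4H-1,3-benzodioxin-6-yl)methyl]-4-(2-hydroxybenzyl)phenol (Tri acetonide) | CC1(C)OCc2cc(Cc3cc(Cc4ccccc4O)ccc3O)ccc2O1 | intermediate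
11 | 2',4',6'-trihydroxyacetophenone | CC(=O)c1c(O)cc(O)cc1O | starting material
12 | 4-[2-hydroxy-5-(2-hydroxybenzyl)benzyl]-6-methylidenecyclohexa-2,4-dien-1-one (Tri o-QM) | C=C1C=C(Cc2cc(Cc3ccccc3O)ccc2O)C=CC1=O | intermediate
13 | 1-(2,4,6-trihydroxy-3-Tri-phenyl)ethanone | CC(=O)c1c(O)cc(O)c(Cc2cc(Cc3cc(Cc4ccccc4O)ccc3O)ccc2O)c1O | intermediate
14 | benzaldehyde | O=Cc1ccccc1 | starting material
15 | (E)-1-(2,4,6-trihydroxy-3-Tri-phenyl)-3-phenylprop-2-en-1-one | O=C(/C=C/c1ccccc1)c1c(O)cc(O)c(Cc2cc(Cc3cc(Cc4ccccc4O)ccc3O)ccc2O)c1O | intermediate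
16 | (2S)-5,7-dihydroxy-2-phenyl-6-Tri-chroman-4-one | O=C1C[C@@H](c2ccccc2)Oc2cc(O)c(Cc3cc(Cc4cc(Cc5ccccc5O)ccc4O)ccc3O)c(O)c21 | intermediate
17 | 4-(2-hydroxybenzyl)-6-methylidenecyclohexa-2,4-dien-1-one (Di o-QM) | C=C1C=C(Cc2ccccc2O)C=CC1=O | intermediate
18 | sarmentosumin D | O=C1C[C@@H](c2ccccc2)Oc2c(Cc3cc(Cc4ccccc4O)ccc3O)c(O)c(Cc3cc(Cc4cc(Cc5ccccc5O)ccc4O)ccc3O)c(O)c21 | target

**Step count and sequence**
Total step count: 8.
Longest linear sequence: 8 (1 → 2 → 6 → 7 → 10 → 13 → 15 → 16 → 18). Compound 6 is used twice.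

**Steps most likely to fail**

*Step 7.* Six free phenols may disorganise the hydrogen-bonding catalyst, so ee and the 6/8 ratio may be poor.
- The fallback sets out from 11 and 14 and puts the ring closure before any benzylation, using the enzyme itself.
- Compounds 11 and 14 are condensed (KOH/EtOH, cold acidification) to pinocembrin chalcone F1.
- Recombinant chalcone isomerase (pH 7.5 buffer, 5 % DMSO, 25 °C) closes it to (2S)-pinocembrin F2 in essentially enantiopure form.
- F2 is hydroxybenzylated with 10 under the conditions of step 5.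
- The product is separated by chromatography from the C-8 regioisomer (2S)-5,7-dihydroxy-2-phenyl-8-Tri-chroman-4-one F3.
- The route is rejoined at 16.

*Step 6.* The hexaphenolate of 13 may enolise or dissolve too poorly.
- The fallback sets out from 11, 14 and 10 and bypasses 13.
- The condensation is run on the small triphenol, and the product is cyclised in the same pot (KOH/EtOH, then NaOAc, reflux) to racemic pinocembrin F4.
- F4 is hydroxybenzylated with 10 (TsOH, HFIP). This gives an unseparated mixture of racemic 6-Tri-pinocembrin F5 and racemic 8-Tri-pinocembrin F6.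
- Brief treatment of the mixture with cold 50 % aq KOH, then pouring into ice-cold HCl, opens all regio- and stereoisomers to one and the same chalcone.
- The route is rejoined at 15.

*Step 4.* The phenolate-stabilised quinone methide 9 may resist hydride, or the dianion may behave badly.
- The fallback sets out from 7 and replaces the anionic cascade by a Negishi cross-coupling.
- Commercial 2-(chloromethyl)phenyl acetate is converted with Zn dust/LiCl in THF into [2-(acetyloxy)benzyl]zinc chloride F7.
- F7 is added slowly to 7 with Pd(OAc)2/SPhos in THF at 25 °C; these conditions tolerate the free phenol.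
- The coupling gives the Tri acetonide monoacetate F8.
- K2CO3/MeOH removes the acetate, and the route is rejoined at 10.

**Further compounds**
F1 | step 7 | pinocembrin chalcone, (E)-1-(2,4,6-trihydroxyphenyl)-3-phenylprop-2-en-1-one | O=C(/C=C/c1ccccc1)c1c(O)cc(O)cc1O
F2 | step 7 | (2S)-pinocembrin | O=C1C[C@@H](c2ccccc2)Oc2cc(O)cc(O)c21
F3 | step 7 | (2S)-5,7-dihydroxy-2-phenyl-8-Tri-chroman-4-one | O=C1C[C@@H](c2ccccc2)Oc2c(Cc3cc(Cc4cc(Cc5ccccc5O)ccc4O)ccc3O)c(O)cc(O)c21
F4 | step 6 | racemic pinocembrin | O=C1CC(c2ccccc2)Oc2cc(O)cc(O)c21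
F5 | step 6 | racemic 6-Tri-pinocembrin | O=C1CC(c2ccccc2)Oc2cc(O)c(Cc3cc(Cc4cc(Cc5ccccc5O)ccc4O)ccc3O)c(O)c21
F6 | step 6 | racemic 8-Tri-pinocembrin | O=C1CC(c2ccccc2)Oc2c(Cc3cc(Cc4cc(Cc5ccccc5O)ccc4O)ccc3O)c(O)cc(O)c21
F7 | step 4 | [2-(acetyloxy)benzyl]zinc chloride | CC(=O)Oc1ccccc1C[Zn]Cl
F8 | step 4 | Tri acetonide monoacetate, 2-({3-[(2,2-dimethyl-4H-1,3-benzodioxin-6-yl)methyl]-4-hydroxyphenyl}methyl)phenyl acetate | CC(=O)Oc1ccccc1Cc1ccc(O)c(Cc2ccc3OC(C)(C)OCc3c2)c1
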